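A direct plan would O-alkylate syringaldehyde with dimethyl chloromalonate to give aldehyde A1 and would turn 4-allyl-2,6-dimethoxyphenol into the silyl-protected allyl aryl ether A2.
It would join the two by an asymmetric γ-aryloxyallylboration to give homoallylic alcohol A3, then finish by ozonolysis, borohydride reduction and desilylation.
Its weakest points would be:
- The allylboration would rest both stereocentres on a lithiated aryl allyl ether, for which Wittig rearrangement and loss of Z geometry are real risks, and it would need a stoichiometric chiral borane.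
- The ozonolysis and reduction would fall on the most advanced material, where two trioxygenated arenes compete for ozone and the α-aryloxy-β-hydroxy aldehyde can epimerise or cleave by retro-aldol reaction.
- The hydroboration, allylation, silylation and desilylation would be four operations spent on arming and protecting ring B with almost no gain in complexity.

**Plan of the new route**
The four primary alcohols (C9, C9' and the two glycerol CH2OH groups) are first taken back to methyl esters.
The cuts then follow in this order: the C7–H bond (ketone), the C8–O4' ether bond (α-chloro-β-keto ester plus ring B phenol), the C8–C9 bond (Claisen condensation with dimethyl carbonate) and the ring A O4–C bond (chloromalonate).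
No ring is formed; both arenes are bought.
Enabling feature: C8 lies between C7 and C9 and carries the ring B aryloxy oxygen, so with C7 as ketone and C9 as ester its hydrogen is acidic and the centre is stereolabile. A dynamic kinetic resolution can therefore funnel both C8 epimers into the one syn (threo) isomer while C7 is reduced.
The C7–C8 bond is made early and without stereochemistry, so no chiral organometallic is needed; no alkene is present, so there is no ozonolysis; ring B's side chain travels as a methyl ester and is unveiled in the one global reduction, so no protecting group is used.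

Key step: step 6

Assumptions:
- Locants follow lignan numbering (C7, C8, C9 on the ring A side chain, primed locants on ring B); threo corresponds to syn in the zigzag drawing.
- The sense of induction in step 6 is taken from aryl ketone reductions with the same catalyst; should it prove opposite, the (R,R) catalyst would be used.

Step 1
Reactants: 1 acetosyringone [1-(4-hydroxy-3,5-dimethoxyphenyl)ethanone]; 2 dimethyl chloromalonate
Product: 3 dimethyl 2-(4-acetyl-2,6-dimethoxyphenoxy)propanedioate
Conditions: K2CO3 (1.5 equiv), MeCN, 60 °C
Reagents that add atoms: dimethyl chloromalonate (2), COC(=O)C(Cl)C(=O)OC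
Why: In this Williamson-type SN2 O-alkylation the para-acyl phenol (pKa about 8) is ionised by K2CO3 and displaces the chloride of the doubly carbonyl-activated malonate, while the methyl ketone is far too weakly acidic to interfere and no stereocentre is formed.

Step 2
Reactants: 3 dimethyl 2-(4-acetyl-2,6-dimethoxyphenoxy)propanedioate; 4 dimethyl carbonate
Product: 6 dimethyl 2-[2,6-dimethoxy-4-(3-methoxy-3-oxopropanoyl)phenoxy]propanedioate, via disodium bis-enolate 5 (not isolated)
Conditions: NaH (3.2 equiv), (MeO)2CO (10 equiv), THF, reflux; then AcOH, 0 °C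
Reagents that add atoms: dimethyl carbonate (4), COC(=O)OC
Why: In this crossed Claisen condensation the first equivalent of NaH stores the aryloxymalonate as its unreactive sodium enolate, the ketone enolate then attacks dimethyl carbonate to form the C8–C9 bond, and deprotonation of the β-keto ester drives the equilibrium, whereas any methoxycarbonylation at the malonate carbon should revert because that product cannot be deprotonated.

Step 3
Reactants: 6 dimethyl 2-[2,6-dimethoxy-4-(3-methoxy-3-oxopropanoyl)phenoxy]propanedioate
Product: 7 dimethyl 2-[4-(2-chloro-3-methoxy-3-oxopropanoyl)-2,6-dimethoxyphenoxy]propanedioate (racemic)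
Conditions: SO2Cl2 (1.05 equiv), CH2Cl2, 0 °C → rt
Reagents that add atoms: sulfuryl chloride, O=S(=O)(Cl)Cl
Why: This electrophilic α-chlorination of a β-keto ester runs through its enol, so one equivalent of SO2Cl2 at 0 °C should react at the strongly enolised C8 well before the barely enolised aryloxymalonate carbon or the acyl-deactivated arene, and the racemic C8 centre is intended.

Step 4
Reactants: 8 sinapic acid [(E)-3-(4-hydroxy-3,5-dimethoxyphenyl)prop-2-enoic acid]
Product: 10 methyl 3-(4-hydroxy-3,5-dimethoxyphenyl)propanoate, via dihydrosinapic acid 9 (not isolated)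
Conditions: H2 (1 atm), 10% Pd/C, MeOH, rt; filter; conc. H2SO4 (cat.), reflux
Reagents that add atoms: methanol, CO
Why: Heterogeneous hydrogenation saturates the cinnamic C=C and Fischer esterification in the same methanol solution gives the methyl ester, neither touching the phenol or the aryl ethers, so ring B's future 3-hydroxypropyl chain is carried at the ester level without a protecting group.

Step 5
Reactants: 7 dimethyl 2-[4-(2-chloro-3-methoxy-3-oxopropanoyl)-2,6-dimethoxyphenoxy]propanedioate; 10 methyl 3-(4-hydroxy-3,5-dimethoxyphenyl)propanoate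
Product: 11 dimethyl 2-(4-{2-[2,6-dimethoxy-4-(3-methoxy-3-oxopropyl)phenoxy]-3-methoxy-3-oxopropanoyl}-2,6-dimethoxyphenoxy)propanedioate (racemic at C8)
Conditions: K2CO3 (2.0 equiv), acetone, 50 °C
Reagents that add atoms: none
Why: This Williamson-type SN2 displacement of the doubly activated secondary chloride by the potassium phenoxide of 10 (the reaction used to make 2-aryloxy-3-oxo esters from phenols and 2-chloro-3-oxo esters) forms the C8–O4' bond, the methyl esters are inert to K2CO3 in acetone, and C8 is left racemic and stereolabile on purpose.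

Step 6
Reactants: 11 dimethyl 2-(4-{2-[2,6-dimethoxy-4-(3-methoxy-3-oxopropyl)phenoxy]-3-methoxy-3-oxopropanoyl}-2,6-dimethoxyphenoxy)propanedioate
Product: 12 dimethyl 2-(4-{(1R,2S)-1-hydroxy-3-methoxy-2-[2,6-dimethoxy-4-(3-methoxy-3-oxopropyl)phenoxy]-3-oxopropyl}-2,6-dimethoxyphenoxy)propanedioate
Conditions: RuCl[(S,S)-TsDPEN](p-cymene) (2 mol %), HCO2H/Et3N (5:2), CH2Cl2, 30 °C
Reagents that add atoms: none
Why: In this Noyori–Ikariya asymmetric transfer hydrogenation with dynamic kinetic resolution, the divalent ruthenium hydride formed from formic acid (CO2 is lost) passes hydride and proton to the C7 ketone through the outer-sphere six-membered metal–ligand bifunctional transition state, while Et3N interconverts the two C8 epimers of 11 through the enol because C8–H lies between the C7 ketone and the C9 ester and carries the aryloxy oxygen. The closest known reaction type is the transfer hydrogenation with dynamic kinetic resolution of α-alkoxy β-aryl β-keto esters with the same catalyst and formic acid–triethylamine, which gives syn α-alkoxy β-hydroxy esters. No ring is closed. C7 is set by the catalyst, ring A lying under the η6-p-cymene ligand so that the (S,S) ligand should deliver hydride to the face that gives 7R (the sense that gives (S)-1-phenylethanol from acetophenone), and C8 is set by the resolution, since the epimer leading to the syn product should be reduced much faster in the matched transition state while the slower one keeps racemising. The step needs chemoselectivity for the ketone over four methyl esters, which a formate-driven ruthenium hydride does not reduce, and needs epimerisation at C8 to outrun reduction, which the 1,3-dicarbonyl acidity secures; once C7 is an alcohol, C8 is no longer acidic enough to epimerise under these conditions.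

Step 7
Reactants: 12 dimethyl 2-(4-{(1R,2S)-1-hydroxy-3-methoxy-2-[2,6-dimethoxy-4-(3-methoxy-3-oxopropyl)phenoxy]-3-oxopropyl}-2,6-dimethoxyphenoxy)propanedioate
Product: 13 (1R,2R)-1-{4-[(1,3-dihydroxypropan-2-yl)oxy]-3,5-dimethoxyphenyl}-2-[4-(3-hydroxypropyl)-2,6-dimethoxyphenoxy]propane-1,3-diol (target)
Conditions: LiBH4 (6 equiv), THF/MeOH (20:1), 0 °C → rt; sat. aq NH4Cl, 0 °C
Reagents that add atoms: none
Why: This global hydride reduction of esters should turn all four methyl esters into the primary alcohols at C9, C9' and the two glycerol carbons, as in the known hydride reductions of 2-aryloxy-3-hydroxy esters and of aryloxymalonates to 2-aryloxypropane-1,3-diols, with the activated α-aryloxy esters reacting first so that C8 loses its acidity before epimerisation or retro-aldol cleavage can compete; neither stereocentre is touched and only the descriptor of C8 changes from S to R through the change in substituent priorities.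

## Compound list
1 | acetosyringone, 1-(4-hydroxy-3,5-dimethoxyphenyl)ethanone | CC(=O)c1cc(OC)c(O)c(OC)c1 | starting material
2 | dimethyl chloromalonate | COC(=O)C(Cl)C(=O)OC | starting material
3 | dimethyl 2-(4-acetyl-2,6-dimethoxyphenoxy)propanedioate | CC(=O)c1cc(OC)c(OC(C(=O)OC)C(=O)OC)c(OC)c1 | intermediate
4 | dimethyl carbonate | COC(=O)OC | starting material
5 | disodium bis-enolate of 6 (malonate enolate and β-keto ester enolate) | [Na+].[Na+].COC(=O)C=C([O-])c1cc(OC)c(OC(C(=O)OC)=C([O-])OC)c(OC)c1 | intermediate
6 | dimethyl 2-[2,6-dimethoxy-4-(3-methoxy-3-oxopropanoyl)phenoxy]propanedioate | COC(=O)CC(=O)c1cc(OC)c(OC(C(=O)OC)C(=O)OC)c(OC)c1 | intermediate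
7 | dimethyl 2-[4-(2-chloro-3-methoxy-3-oxopropanoyl)-2,6-dimethoxyphenoxy]propanedioate, racemic | COC(=O)C(Cl)C(=O)c1cc(OC)c(OC(C(=O)OC)C(=O)OC)c(OC)c1 | intermediate
8 | sinapic acid, (E)-3-(4-hydroxy-3,5-dimethoxyphenyl)prop-2-enoic acid | COc1cc(/C=C/C(=O)O)cc(OC)c1O | starting material
9 | dihydrosinapic acid, 3-(4-hydroxy-3,5-dimethoxyphenyl)propanoic acid | COc1cc(CCC(=O)O)cc(OC)c1O | intermediate
10 | methyl 3-(4-hydroxy-3,5-dimethoxyphenyl)propanoate | COc1cc(CCC(=O)OC)cc(OC)c1O | intermediate
11 | dimethyl 2-(4-{2-[2,6-dimethoxy-4-(3-methoxy-3-oxopropyl)phenoxy]-3-methoxy-3-oxopropanoyl}-2,6-dimethoxyphenoxy)propanedioate, racemic at C8 | COC(=O)CCc1cc(OC)c(OC(C(=O)OC)C(=O)c2cc(OC)c(OC(C(=O)OC)C(=O)OC)c(OC)c2)c(OC)c1 | intermediate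
12 | dimethyl 2-(4-{(1R,2S)-1-hydroxy-3-methoxy-2-[2,6-dimethoxy-4-(3-methoxy-3-oxopropyl)phenoxy]-3-oxopropyl}-2,6-dimethoxyphenoxy)propanedioate | COc1cc([C@@H](O)[C@@H](C(=O)OC)Oc2c(OC)cc(CCC(=O)OC)cc2OC)cc(OC)c1OC(C(=O)OC)C(=O)OC | intermediate
13 | (1R,2R)-1-{4-[(1,3-dihydroxypropan-2-yl)oxy]-3,5-dimethoxyphenyl}-2-[4-(3-hydroxypropyl)-2,6-dimethoxyphenoxy]propane-1,3-diol | COc1cc([C@@H](O)[C@@H](CO)Oc2c(OC)cc(CCCO)cc2OC)cc(OC)c1OC(CO)CO | target

Total step count: 7. Longest linear sequence: 6 (steps 1, 2, 3, 5, 6, 7).

**Steps most likely to fail**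

Step 6. The bulky 2,6-dimethoxyaryloxy group at C8 and the electron-rich ring A ketone may slow hydride transfer, or may erode the facial and syn/anti discrimination on which the resolution depends. The fallback sets both centres by an Evans syn-glycolate aldol reaction. It sets out from phenol 10 and chloromalonate 2. Phenol 10 would be O-alkylated with commercial (S)-4-benzyl-3-(bromoacetyl)oxazolidin-2-one F1 (K2CO3, acetone, rt) to give (S)-4-benzyl-3-{[2,6-dimethoxy-4-(3-methoxy-3-oxopropyl)phenoxy]acetyl}oxazolidin-2-one F2. Separately, syringaldehyde F3 and 2 (K2CO3, MeCN, 60 °C) would give dimethyl 2-(4-formyl-2,6-dimethoxyphenoxy)propanedioate F4. The Z-boron enolate of F2 (Bu2BOTf, iPr2NEt, CH2Cl2, −78 °C) would add to F4 through the Zimmerman–Traxler chair, the (S)-benzyl auxiliary directing formation of the syn aldol adduct F5 with the (1R,2S) configuration. LiBH4 (THF/MeOH, 0 °C → rt) would then remove the auxiliary reductively and reduce the three methyl esters in the same operation, coming back to the route at target 13.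

Step 5. The hindered phenoxide of 10 may fail to displace the secondary chloride of 7, with attack at chlorine or enolisation of 7 stalling the substitution. The fallback forms the same C8–O bond by carbenoid O–H insertion under neutral conditions. It sets out from β-keto ester 6 and phenol 10. Regitz diazo transfer to 6 (4-acetamidobenzenesulfonyl azide, Et3N, MeCN, rt) can only occur at the CH2 group and would give dimethyl 2-[4-(2-diazo-3-methoxy-3-oxopropanoyl)-2,6-dimethoxyphenoxy]propanedioate F6. Rh2(OAc)4 (1 mol %) in CH2Cl2 at 40 °C with 10 would then insert the rhodium carbenoid into the phenol O–H bond, coming back to the route at 11.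

Step 2. The malonate enolate may not survive hot NaH and dimethyl carbonate, or the condensation may stall with the ketone unreacted. The fallback builds the β-keto ester from the aldehyde oxidation level without strong base. It sets out from chloromalonate 2, which with syringaldehyde F3 gives aldehyde F4 as described in the fallback for step 6. Addition of methyl diazoacetate F7 to F4 (DBU 0.5 equiv, MeCN, rt) would give racemic dimethyl 2-[4-(2-diazo-1-hydroxy-3-methoxy-3-oxopropyl)-2,6-dimethoxyphenoxy]propanedioate F8. Rh2(OAc)4 (1 mol %, CH2Cl2, rt) would then trigger loss of nitrogen and a 1,2-hydride shift, coming back to the route at 6.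

## Further compounds
F1 | step 6 | (S)-4-benzyl-3-(bromoacetyl)oxazolidin-2-one | O=C(CBr)N1[C@@H](Cc2ccccc2)COC1=O
F2 | step 6 | (S)-4-benzyl-3-{[2,6-dimethoxy-4-(3-methoxy-3-oxopropyl)phenoxy]acetyl}oxazolidin-2-one | COC(=O)CCc1cc(OC)c(OCC(=O)N2[C@@H](Cc3ccccc3)COC2=O)c(OC)c1
F3 | step 6 | syringaldehyde, 4-hydroxy-3,5-dimethoxybenzaldehyde | COc1cc(C=O)cc(OC)c1O
F4 | step 6 | dimethyl 2-(4-formyl-2,6-dimethoxyphenoxy)propanedioate | COC(=O)C(Oc1c(OC)cc(C=O)cc1OC)C(=O)OC
F5 | step 6 | dimethyl 2-(4-{(1R,2S)-3-[(S)-4-benzyl-2-oxooxazolidin-3-yl]-1-hydroxy-2-[2,6-dimethoxy-4-(3-methoxy-3-oxopropyl)phenoxy]-3-oxopropyl}-2,6-dimethoxyphenoxy)propanedioate | COc1cc([C@@H](O)[C@@H](C(=O)N2[C@@H](Cc3ccccc3)COC2=O)Oc4c(OC)cc(CCC(=O)OC)cc4OC)cc(OC)c1OC(C(=O)OC)C(=O)OC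
F6 | step 5 | dimethyl 2-[4-(2-diazo-3-methoxy-3-oxopropanoyl)-2,6-dimethoxyphenoxy]propanedioate | COC(=O)C(=[N+]=[N-])C(=O)c1cc(OC)c(OC(C(=O)OC)C(=O)OC)c(OC)c1
F7 | step 2 | methyl diazoacetate | COC(=O)C=[N+]=[N-]
F8 | step 2 | dimethyl 2-[4-(2-diazo-1-hydroxy-3-methoxy-3-oxopropyl)-2,6-dimethoxyphenoxy]propanedioate, racemic | COC(=O)C(=[N+]=[N-])C(O)c1cc(OC)c(OC(C(=O)OC)C(=O)OC)c(OC)c1
A1 | direct plan | dimethyl 2-(4-formyl-2,6-dimethoxyphenoxy)propanedioate | COC(=O)C(Oc1c(OC)cc(C=O)cc1OC)C(=O)OC
A2 | direct plan | triethyl{3-[3,5-dimethoxy-4-(prop-2-en-1-yloxy)phenyl]propoxy}silane | C=CCOc1c(OC)cc(CCCO[Si](CC)(CC)CC)cc1OC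
A3 | direct plan | dimethyl 2-(4-{(1R,2R)-2-[2,6-dimethoxy-4-(3-triethylsilyloxypropyl)phenoxy]-1-hydroxybut-3-en-1-yl}-2,6-dimethoxyphenoxy)propanedioate | COc1cc([C@@H](O)[C@@H](C=C)Oc2c(OC)cc(CCCO[Si](CC)(CC)CC)cc2OC)cc(OC)c1OC(C(=O)OC)C(=O)OC
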